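Conventions. Compound numbers are those of the compound list after the steps. Decalin intermediates carry labdane atom numbers: ring A = C1–C5 and C10, ring B = C5–C10, C17 on C8, C18 (methyl) and C19 on C4, C20 on C10, side chain C11–C16. α is the face of H5, β the face of C20. TBDPS = tert-butyldiphenylsilyl, TBS = tert-butyldimethylsilyl.

Assumption: the (R)-auxiliary 2 is taken to give the (S)-configured quaternary carbon of 4 in step 2; if the facial sense were the opposite, the (S)-antipode of 2 would be used and nothing else would change.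

## Analysis of the target

The target 29 is a labdane with a trans-decalin (ring A: C1–C5, C10; ring B: C5–C10) and four oxygen heterocycles. These are a δ-lactone C19(=O)–O–C20 that bridges the 1,3-diaxial positions 4β and 10β (a 3-oxabicyclo[3.3.1]nonanone with ring A), a spiro-oxirane C8–O–C17, a spiro-oxolane O–C9–C11–C12–C13, and a spiro 2,3-dihydrofuran C13–C14=C15–O–C16. It has seven stereocentres (4S,5R,6R,8R,9S,10S,13R): six are contiguous on the decalin and C13 is remote. C4 and C10 are quaternary, and C8, C9 and C13 are fully substituted and oxygenated. Ring B carries three β-axial groups (6-OAc, the oxirane oxygen on C8, C20) that shield its β face.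

The feature that the route is built on is the pair O–C8 (β, axial) and O–C9 (α, axial). The two oxygens are trans-diaxial on adjacent carbons, and the oxygen on C8 is tied back to C17. This is the array that a Payne rearrangement of an 8α,9α-epoxy-17-ol leaves behind, and the C9 alkoxide that such a rearrangement sets free sits five atoms from C13. A direct epoxidation of an 8(17)-alkene would come from the open α face and give the wrong oxirane, so the β-oxirane has to be made indirectly in any case.

The sensitive groups are these. The 9,13-epoxy-15,16-epoxy-14-ene unit opens to a 9-hydroxy furan with traces of acid. The terminal oxirane and the acetate limit the use of acid, hydride and strong base. A free 6β-alkoxide is 1,3-diaxial to C19 and can take over the lactone. The hard parts are therefore the two adjacent spiro centres C8/C9, the contra-thermodynamic dihydrofuran, the cis relation of the two quaternary carbons C4 and C10, and the order of events at C6.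

## Retrosynthetic reasoning

29 ⇒ 27 ⇒ 25. The acetate is put on last. The enol ether C14=C15 is taken back to the saturated spiro γ-lactone 25 (C15 at the acid level). Unlike 29, 25 tolerates traces of acid, and it is exactly what a conjugate addition to a butenolide delivers. Forward, a partial reduction to lactol 26 and a dehydration to 27 have to leave the hindered δ-lactone alone. O6 stays silylated until the end so that no 6β-alkoxide meets C19.

25 ⇒ 22 (key disconnection). The O–C13 bond of the oxolane and the O–C8 bond of the spiro-oxirane are cut, and the oxygen on C9 is reconnected to C8. This gives the 8α,9α-epoxide 22 with a silyl-protected hydroxyl on C17 and a butenolide at the end of the side chain. The cut is made here because it removes both spiro rings and three stereocentres (C8, C9, C13) in one retrosynthetic step. It also replaces the inaccessible β-face epoxidation by an α-face epoxidation of a flat tetrasubstituted alkene. Forward, unmasking the C17 alkoxide has to trigger a Payne rearrangement (C8 inverted, 9α-alkoxide released) and then a 5-exo-trig oxa-Michael addition to C13.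

22 ⇒ 21 ⇒ 18 + 19. The oxirane is removed to the Δ8 alkene 21, whose α face is the only open one. The C12–C13 bond between an sp3 and an sp2 carbon is cut to the vinyl compound 18 and the bromobutenolide 19. Forward, this is a hydroboration at C12 and a B-alkyl cross-coupling that brings in the butenolide at its final oxidation level.

18 ⇒ 17 ⇒ 16 ⇒ 15. These are functional group changes only: the silyl ether from the 6β-alcohol, the 6β-alcohol from the C6 ketone (hydride from the α face), and the vinyl group from the C11 aldehyde. They lead back to the keto enal lactone 15, in which ring B carries all its handles (C6=O, Δ8, C17–O, C11=O).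

15 ⇒ 14 ⇒ 10 + 12. The lactone is opened to a C19 carboxamide and the C20 hydroxyl (lactol 14), and ring B is cut at C7–C8 and C9–C10. This is a [4+2] cycloaddition of the ring-A 2-ethoxy diene 10 with the ynal 12. The cut is chosen because one cycloaddition gives ring B, the quaternary C10, the Δ8 alkene and, as an enol ether, the C6 oxygen. The carboxamide on C4 has to steer the alkyne to the α face of C10. The later lactonisation then removes the auxiliary and proves that C19 and C20 are cis.

10 ⇒ 9 ⇒ 7 + 8, 7 ⇒ 6 ⇒ 4 ⇒ 3 ⇒ 1 + 2, and 12 ⇒ 11. The diene comes from the bromo enal 7 and the stannane 8, and 7 from the ketone 6 by haloformylation (6 can enolise only toward C10). The quaternary C4 of 6 comes from a Birch reduction–methylation of the chiral benzamide 3, made from 1 and 2. The ynal 12 is the formylation product of the silyl propargyl ether 11.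

## Alternatives that were turned down

Alternative 1: the textbook route cuts ring B from ring A by a Robinson annulation. An asymmetric annulation would give the angularly substituted enedione A1 with C10 in place. C4 would follow by reductive carboxylation and methylation, the side chain by organometallic addition to the C9 ketone, the oxirane by a sulfur ylide on a C8 ketone, and the dihydrofuran from a butenolide. It was turned down for three reasons. A1 has no handle at C6. It needs a deoxygenation at C3. It sets C4, C5, C6, C8, C9 and C13 one at a time, with a doubtful facial outcome for the addition to the hindered C9 ketone. The count comes to well over 25 steps.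

Alternative 2: a polyene bicyclisation cuts C4–C5 and C9–C10 together. An oxidative radical cyclisation of an open-chain α-methyl β-keto ester with Mn(OAc)3 and Cu(OAc)2 would give the decalin A2 in one operation, with C4, C5 and C10 set as a group. It was turned down because A2 comes with a C3 ketone that must be removed, with hydrogen on C9 and with no oxygen or handle at C6. The C9–O bond and the 6β-oxygen would then need C–H oxidations at a hindered tertiary allylic site and at an unactivated methylene. No intrinsic or directed selectivity can be argued for either (allylic oxidation of an 8(17)-ene goes to C7). The corrective steps would cost more than the cascade wins.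

Alternative 3: only the O–C13 bond is cut. The forward step would be an anodic, dearomatising spiro-etherification of the 9-hydroxy furan A3. It was turned down for mechanistic reasons. A furan radical cation is attacked at its α-carbons (C15, C16), so the C9 hydroxyl would close a six-membered ether at C16 or the ring would be dialkoxylated. The change that is needed is a redox-neutral hydroalkoxylation against the aromatic stabilisation, which acid reverses. An oxidised C16 acetal would have to be reduced under Lewis acid, which the product does not survive. A3 would also still need the whole core, including the β-oxirane.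

Key step: step 15

## Steps

Step 1
Reactants: 1 2-methoxybenzoyl chloride; 2 (2R)-2-(methoxymethyl)pyrrolidine
Product: 3 (2-methoxyphenyl)[(2R)-2-(methoxymethyl)pyrrolidin-1-yl]methanone
Conditions: Et3N, CH2Cl2, 0 → 23 °C
Reagents that add atoms: none
Why: Acylation of the secondary amine by the acid chloride (amide formation); it attaches the chiral auxiliary that will control C4.

Step 2
Reactants: 3 (2-methoxyphenyl)[(2R)-2-(methoxymethyl)pyrrolidin-1-yl]methanone
Product: 4 [(1S)-2-methoxy-1-methylcyclohexa-2,5-dien-1-yl][(2R)-2-(methoxymethyl)pyrrolidin-1-yl]methanone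
Conditions: K, NH3/THF, t-BuOH (1 equiv), −78 °C; then MeI, −78 °C; NH4Cl
Reagents that add atoms: iodomethane CI
Why: Birch reduction of the benzamide gives the amide enolate, which is methylated at the ipso carbon (Birch reduction–alkylation). The chelating methoxymethyl arm of the auxiliary fixes the enolate geometry and shields one face, so the quaternary carbon C4 should form as one diastereomer.

Step 3
Reactants: 4 [(1S)-2-methoxy-1-methylcyclohexa-2,5-dien-1-yl][(2R)-2-(methoxymethyl)pyrrolidin-1-yl]methanone
Product: 6 (2S)-2-{[(2R)-2-(methoxymethyl)pyrrolidin-1-yl]carbonyl}-2-methylcyclohexan-1-one, via cyclohexenone 5 (not isolated)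
Conditions: 1 M HCl, THF, 23 °C; then H2 (1 atm), Pd/C, EtOAc, 23 °C
Reagents that add atoms: water O
Why: Hydrolysis of the enol ether gives the β-keto amide 5, whose alkene cannot move into conjugation past the quaternary carbon. Hydrogenation then removes this disubstituted alkene, and the quaternary centre cannot epimerise.

Step 4
Reactants: 6 (2S)-2-{[(2R)-2-(methoxymethyl)pyrrolidin-1-yl]carbonyl}-2-methylcyclohexan-1-one
Product: 7 (3R)-2-bromo-3-{[(2R)-2-(methoxymethyl)pyrrolidin-1-yl]carbonyl}-3-methylcyclohex-1-ene-1-carbaldehyde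
Conditions: PBr3, DMF, CHCl3, 0 → 45 °C; then NaOAc (aq)
Reagents that add atoms: N,N-dimethylformamide CN(C)C=O; phosphorus tribromide BrP(Br)Br; water O
Why: Vilsmeier–Haack–Arnold bromoformylation. The ketone can enolise only toward C10, so one β-bromo enal forms, with C20 as the aldehyde and a halide on C5 for the coupling.

Step 5
Reactants: 7 (3R)-2-bromo-3-{[(2R)-2-(methoxymethyl)pyrrolidin-1-yl]carbonyl}-3-methylcyclohex-1-ene-1-carbaldehyde; 8 tributyl(1-ethoxyethenyl)stannane
Product: 9 (3S)-2-(1-ethoxyethenyl)-3-{[(2R)-2-(methoxymethyl)pyrrolidin-1-yl]carbonyl}-3-methylcyclohex-1-ene-1-carbaldehyde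
Conditions: Pd(PPh3)4 (5 mol%), CuI (10 mol%), DMF, 60 °C
Reagents that add atoms: none
Why: Stille coupling of an activated β-bromo enal with an α-alkoxyvinylstannane; it installs C6 and C7 as the 2-ethoxy diene, and copper iodide helps the transmetalation at the hindered position.

Step 6
Reactants: 9 (3S)-2-(1-ethoxyethenyl)-3-{[(2R)-2-(methoxymethyl)pyrrolidin-1-yl]carbonyl}-3-methylcyclohex-1-ene-1-carbaldehyde
Product: 10 [(1S)-2-(1-ethoxyethenyl)-3-(hydroxymethyl)-1-methylcyclohex-2-en-1-yl][(2R)-2-(methoxymethyl)pyrrolidin-1-yl]methanone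
Conditions: NaBH4, EtOH, 0 °C
Reagents that add atoms: none
Why: 1,2-Reduction of the conjugated aldehyde to the C20 alcohol; the tertiary amide and the enol ether do not react with borohydride, and the diene becomes electron-rich for the cycloaddition.

Step 7
Reactants: 11 tert-butyl(diphenyl)(prop-2-yn-1-yloxy)silane
Product: 12 4-{[tert-butyl(diphenyl)silyl]oxy}but-2-ynal
Conditions: n-BuLi, THF, −78 °C; DMF, −78 → 0 °C; inverse quench into KH2PO4 (aq)
Reagents that add atoms: N,N-dimethylformamide CN(C)C=O
Why: Lithiation of the terminal alkyne and formylation with DMF; the buffered inverse quench keeps the liberated amine from adding to the ynal.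

Step 8
Reactants: 10 [(1S)-2-(1-ethoxyethenyl)-3-(hydroxymethyl)-1-methylcyclohex-2-en-1-yl][(2R)-2-(methoxymethyl)pyrrolidin-1-yl]methanone; 12 4-{[tert-butyl(diphenyl)silyl]oxy}but-2-ynal
Product: 14 11,20-lactol of the cycloadduct: 6-ethoxy-11,20-epoxy-11-hydroxy-17-(TBDPS-oxy)-12,13,14,15,16-pentanorlabda-5,8-dien-19-oic acid (2R)-2-(methoxymethyl)pyrrolidide (4α-methyl; C20 β), via hydroxy enal cycloadduct 13 (not isolated)
Conditions: 12 (1.5 equiv), 2,6-di-tert-butyl-4-methylphenol (cat.), toluene, 90 °C, sealed tube
Reagents that add atoms: none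
Why: Thermal Diels–Alder reaction of a 2-alkoxy diene with an ynal. The terminus C7, activated by the 6-ethoxy group, should bond to the alkyne carbon that bears the silyloxymethyl group, and the hindered terminus C10 to the formyl-bearing carbon; electronic and steric preferences agree. The bulky carboxamide on C4 should stand pseudoaxial, because allylic strain with the 1-ethoxyvinyl group keeps the methyl group in the plane, so the alkyne should add to the opposite face and C20 should end cis to C19; the hydroxy enal 13 then closes to lactol 14.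

Step 9
Reactants: 14 11,20-lactol of the cycloadduct (6-ethoxy-Δ5,8 diene, 19-pyrrolidide, 17-OTBDPS)
Product: 15 6,11-dioxo-17-(TBDPS-oxy)-12,13,14,15,16-pentanorlabd-8-en-19,20-olide (4α-methyl, 5α-H)
Conditions: p-TsOH·H2O (1.5 equiv), MeCN/H2O (10:1), 45 °C
Reagents that add atoms: water O
Why: Acid hydrolyses the enol ether with protonation of C5 from the open α face (trans-decalin, also the stable epimer next to the C6 ketone). Through the open hydroxy enal, the C20 hydroxyl attacks the 1,3-diaxial amide (N→O acyl transfer, driven by relief of the diaxial strain and protonation of the amine), which releases the auxiliary and forms the δ-lactone. Only an adduct with C19 and C20 cis can lactonise, so the step also checks the facial outcome of step 8.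

Step 10
Reactants: 15 6,11-dioxo-17-(TBDPS-oxy)-12,13,14,15,16-pentanorlabd-8-en-19,20-olide
Product: 16 6-oxo-17-(TBDPS-oxy)-13,14,15,16-tetranorlabda-8,11-dien-19,20-olide
Conditions: CH2I2, Zn, Ti(O-i-Pr)4, THF, 23 °C
Reagents that add atoms: diiodomethane ICI
Why: Takai-type methylenation with the gem-dizinc/titanium reagent converts the aldehyde chemoselectively in the presence of the ketone and the lactone; being non-basic, it avoids deprotonation of the doubly activated C7 methylene that a phosphorus ylide could cause.

Step 11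
Reactants: 16 6-oxo-17-(TBDPS-oxy)-13,14,15,16-tetranorlabda-8,11-dien-19,20-olide
Product: 17 6β-hydroxy-17-(TBDPS-oxy)-13,14,15,16-tetranorlabda-8,11-dien-19,20-olide
Conditions: NaBH4, CeCl3·7H2O, MeOH/THF, −78 °C
Reagents that add atoms: none
Why: Luche reduction; hydride can reach C6 only from the α face because C20 and the lactone bridge cover the β face, so the axial 6β-alcohol (6R) should result. At −78 °C the boron- or cerium-bound oxygen should not open the hindered lactone.

Step 12
Reactants: 17 6β-hydroxy-17-(TBDPS-oxy)-13,14,15,16-tetranorlabda-8,11-dien-19,20-olide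
Product: 18 6β-(TBS-oxy)-17-(TBDPS-oxy)-13,14,15,16-tetranorlabda-8,11-dien-19,20-olide
Conditions: TBSOTf, 2,6-lutidine, CH2Cl2, −40 → 0 °C
Reagents that add atoms: tert-butyldimethylsilyl trifluoromethanesulfonate CC(C)(C)[Si](C)(C)OS(=O)(=O)C(F)(F)F
Why: Silylation of the hindered axial alcohol with the silyl triflate; the ether prevents hydroxyl-directed epoxidation from the β face in step 14 and keeps O6 from attacking C19 in the basic steps.

Step 13
Reactants: 18 6β-(TBS-oxy)-17-(TBDPS-oxy)-13,14,15,16-tetranorlabda-8,11-dien-19,20-olide; 19 4-bromofuran-2(5H)-one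
Product: 21 6β-(TBS-oxy)-17-(TBDPS-oxy)labda-8,13-diene-19,20:15,16-diolide, via alkylborane 20 (not isolated)
Conditions: 9-BBN (1.5 equiv), THF, 0 → 23 °C; then 19, PdCl2(dppf) (5 mol%), AsPh3 (10 mol%), K3PO4 (3 M in H2O), DMF, 23 °C
Reagents that add atoms: none
Why: 9-BBN adds to the terminal carbon of the vinyl group only (the tetrasubstituted C8=C9 is inert), and the B-alkyl Suzuki–Miyaura coupling with the vinylogous acyl bromide 19 forms C12–C13 and brings in the butenolide at its final oxidation level.

Step 14
Reactants: 21 6β-(TBS-oxy)-17-(TBDPS-oxy)labda-8,13-diene-19,20:15,16-diolide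
Product: 22 8α,9α-epoxy-6β-(TBS-oxy)-17-(TBDPS-oxy)labd-13-ene-19,20:15,16-diolide
Conditions: mCPBA, NaHCO3, CH2Cl2, 0 °C
Reagents that add atoms: 3-chloroperoxybenzoic acid OOC(=O)c1cccc(Cl)c1
Why: Prilezhaev epoxidation of the only electron-rich alkene (the butenolide alkene is electron-poor). C20 with the lactone bridge and the axial 6β-silyloxy group cover the β face, so oxygen is delivered to the α face; this fixes the configuration of the C9–O bond.

Step 15
Reactants: 22 8α,9α-epoxy-6β-(TBS-oxy)-17-(TBDPS-oxy)labd-13-ene-19,20:15,16-diolide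
Product: 25 (13R)-8β,17:9α,13-diepoxy-6β-(TBS-oxy)labdane-19,20:15,16-diolide, via epoxy alcohol 23 (not isolated), via rearranged epoxy alcohol 24 (not isolated)
Conditions: Bu4NF·3H2O (1.3 equiv), THF, 0 → 23 °C
Reagents that add atoms: none
Why: Fluoride cleaves the primary Si–O bond of 22, and the C17 alkoxide so formed attacks C8 from the β side, anti to the breaking C8–O bond (3-exo-tet, Payne rearrangement of a 2,3-epoxy alcohol under aprotic alkoxide conditions); this turns the 8α,9α-oxirane into the 8β,17-oxirane with inversion at C8 and releases the 9α-alkoxide of 24 with its C9–O bond untouched. This tertiary alkoxide sits five atoms from the β-carbon C13 of the butenolide and adds to it (5-exo-trig oxa-Michael addition, the known base-mediated spirocyclisation of hydroxyalkyl butenolides), which closes the oxolane; the lactone enolate is protonated by the water of the reagent. The closest known reaction type is the Payne rearrangement run with capture of the rearranged alkoxide in the same flask, as in epoxy alcohol cascades. C8 is set stereospecifically by the inversion, C9 by the α-epoxidation of step 14, and C13 by the face of the butenolide that the alkoxide reaches; this last choice has little steric bias, but the conjugate addition is reversible under the conditions, so the ratio is under thermodynamic control and unwanted epimer can be resubmitted. The Payne equilibrium alone favours the tetrasubstituted oxirane and the primary alkoxide; it is drained by the conjugate addition, which consumes the tertiary alkoxide. The step needs cleavage of the primary silyl ether in the presence of the 6β-silyl ether, which the axial, doubly flanked position of O6 should secure, and it needs the alkoxide to reach C8 before it reaches any silyl or acyl group, which the three-membered transition state should secure.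

Step 16
Reactants: 25 (13R)-8β,17:9α,13-diepoxy-6β-(TBS-oxy)labdane-19,20:15,16-diolide
Product: 26 (13R)-8β,17:9α,13:15,16-triepoxy-15-hydroxy-6β-(TBS-oxy)labdan-19,20-olide (lactol, both C15 epimers)
Conditions: i-Bu2AlH (1.2 equiv), CH2Cl2, −78 °C; potassium sodium tartrate (aq)
Reagents that add atoms: none
Why: Partial reduction of the γ-lactone to the lactol. The δ-lactone has a quaternary α-carbon inside the bicyclo[3.3.1] frame and is flanked by the 6β-silyloxy group, so it should react far more slowly at −78 °C; the oxiranes are inert at this temperature.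

Step 17
Reactants: 26 (13R)-8β,17:9α,13:15,16-triepoxy-15-hydroxy-6β-(TBS-oxy)labdan-19,20-olide
Product: 27 (13R)-8β,17:9α,13:15,16-triepoxy-6β-(TBS-oxy)labd-14-en-19,20-olide
Conditions: MsCl, Et3N, CH2Cl2, −20 → 40 °C
Reagents that add atoms: none
Why: Mesylation of the hemiacetal hydroxyl and loss of mesylate through the oxocarbenium ion, then removal of a C14 proton by the amine, give the cyclic enol ether (the standard lactol-to-dihydrofuran dehydration); the medium stays basic, which the acid-labile spiro enol ether needs.

Step 18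
Reactants: 27 (13R)-8β,17:9α,13:15,16-triepoxy-6β-(TBS-oxy)labd-14-en-19,20-olide
Product: 29 (4S,5R,6R,8R,9S,10S,13R)-6β-acetoxy-8β,17:9α,13:15,16-triepoxylabd-14-en-19,20-olide (target), via alcohol 28 (not isolated)
Conditions: Bu4NF (1.5 equiv), AcOH (1.0 equiv), THF, 45 °C; then Ac2O, DMAP, Et3N, CH2Cl2, 0 → 23 °C
Reagents that add atoms: acetic anhydride CC(=O)OC(C)=O
Why: Buffered fluoride removes the hindered silyl ether without a free alkoxide, which could move the lactone to O6, and without free acid, which would open the spiro enol ether. The axial alcohol 28 is acetylated in the same flask by DMAP-catalysed acyl transfer; no stereocentre is touched.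

## Compound list

1 | 2-methoxybenzoyl chloride | COc1ccccc1C(Cl)=O | starting material
2 | (2R)-2-(methoxymethyl)pyrrolidine | COC[C@H]1CCCN1 | starting material
3 | (2-methoxyphenyl)[(2R)-2-(methoxymethyl)pyrrolidin-1-yl]methanone | COC[C@H]1CCCN1C(=O)c1ccccc1OC | intermediate
4 | [(1S)-2-methoxy-1-methylcyclohexa-2,5-dien-1-yl][(2R)-2-(methoxymethyl)pyrrolidin-1-yl]methanone | C[C@]1(C(=O)N2CCC[C@@H]2COC)C=CCC=C1OC | intermediate
5 | (2S)-2-{[(2R)-2-(methoxymethyl)pyrrolidin-1-yl]carbonyl}-2-methylcyclohex-3-en-1-one | C[C@]1(C(=O)N2CCC[C@@H]2COC)C=CCCC1=O | intermediate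
6 | (2S)-2-{[(2R)-2-(methoxymethyl)pyrrolidin-1-yl]carbonyl}-2-methylcyclohexan-1-one | C[C@]1(C(=O)N2CCC[C@@H]2COC)CCCCC1=O | intermediate
7 | (3R)-2-bromo-3-{[(2R)-2-(methoxymethyl)pyrrolidin-1-yl]carbonyl}-3-methylcyclohex-1-ene-1-carbaldehyde | C[C@]1(C(=O)N2CCC[C@@H]2COC)CCCC(C=O)=C1Br | intermediate
8 | tributyl(1-ethoxyethenyl)stannane | CCCC[Sn](CCCC)(CCCC)C(=C)OCC | starting material
9 | (3S)-2-(1-ethoxyethenyl)-3-{[(2R)-2-(methoxymethyl)pyrrolidin-1-yl]carbonyl}-3-methylcyclohex-1-ene-1-carbaldehyde | C[C@]1(C(=O)N2CCC[C@@H]2COC)CCCC(C=O)=C1C(=C)OCC | intermediate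
10 | [(1S)-2-(1-ethoxyethenyl)-3-(hydroxymethyl)-1-methylcyclohex-2-en-1-yl][(2R)-2-(methoxymethyl)pyrrolidin-1-yl]methanone | C[C@]1(C(=O)N2CCC[C@@H]2COC)CCCC(CO)=C1C(=C)OCC | intermediate
11 | tert-butyl(diphenyl)(prop-2-yn-1-yloxy)silane | C#CCO[Si](c1ccccc1)(c1ccccc1)C(C)(C)C | starting material
12 | 4-{[tert-butyl(diphenyl)silyl]oxy}but-2-ynal | O=CC#CCO[Si](c1ccccc1)(c1ccccc1)C(C)(C)C | intermediate
13 | hydroxy enal cycloadduct: 6-ethoxy-20-hydroxy-11-oxo-17-(TBDPS-oxy)-12,13,14,15,16-pentanorlabda-5,8-dien-19-oic acid (2R)-2-(methoxymethyl)pyrrolidide (4α-methyl, C20 β) | CCOC1=C2[C@@](C)(C(=O)N3CCC[C@@H]3COC)CCC[C@]2(CO)C(C=O)=C(CO[Si](c2ccccc2)(c2ccccc2)C(C)(C)C)C1 | intermediate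
14 | 11,20-lactol of 13: 6-ethoxy-11,20-epoxy-11-hydroxy-17-(TBDPS-oxy)-12,13,14,15,16-pentanorlabda-5,8-dien-19-oic acid (2R)-2-(methoxymethyl)pyrrolidide | CCOC1=C2[C@@](C)(C(=O)N3CCC[C@@H]3COC)CCC[C@@]23COC(O)C3=C(CO[Si](c2ccccc2)(c2ccccc2)C(C)(C)C)C1 | intermediate
15 | 6,11-dioxo-17-(TBDPS-oxy)-12,13,14,15,16-pentanorlabd-8-en-19,20-olide (4α-methyl, 5α-H) | O=C1CC(CO[Si](c2ccccc2)(c2ccccc2)C(C)(C)C)=C(C=O)[C@]23CCC[C@](C)(C(=O)OC2)[C@H]13 | intermediate
16 | 6-oxo-17-(TBDPS-oxy)-13,14,15,16-tetranorlabda-8,11-dien-19,20-olide | O=C1CC(CO[Si](c2ccccc2)(c2ccccc2)C(C)(C)C)=C(C=C)[C@]23CCC[C@](C)(C(=O)OC2)[C@H]13 | intermediate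
17 | 6β-hydroxy-17-(TBDPS-oxy)-13,14,15,16-tetranorlabda-8,11-dien-19,20-olide | O[C@@H]1CC(CO[Si](c2ccccc2)(c2ccccc2)C(C)(C)C)=C(C=C)[C@]23CCC[C@](C)(C(=O)OC2)[C@H]13 | intermediate
18 | 6β-(TBS-oxy)-17-(TBDPS-oxy)-13,14,15,16-tetranorlabda-8,11-dien-19,20-olide | CC(C)(C)[Si](C)(C)O[C@@H]1CC(CO[Si](c2ccccc2)(c2ccccc2)C(C)(C)C)=C(C=C)[C@]23CCC[C@](C)(C(=O)OC2)[C@H]13 | intermediate
19 | 4-bromofuran-2(5H)-one | BrC1=CC(=O)OC1 | starting material
20 | 12-(9-borabicyclo[3.3.1]nonan-9-yl)-6β-(TBS-oxy)-17-(TBDPS-oxy)-13,14,15,16-tetranorlabd-8-en-19,20-olide | CC(C)(C)[Si](C)(C)O[C@@H]1CC(CO[Si](c2ccccc2)(c2ccccc2)C(C)(C)C)=C(CCB2C4CCCC2CCC4)[C@]23CCC[C@](C)(C(=O)OC2)[C@H]13 | intermediate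
21 | 6β-(TBS-oxy)-17-(TBDPS-oxy)labda-8,13-diene-19,20:15,16-diolide | CC(C)(C)[Si](C)(C)O[C@@H]1CC(CO[Si](c2ccccc2)(c2ccccc2)C(C)(C)C)=C(CCC2=CC(=O)OC2)[C@]23CCC[C@](C)(C(=O)OC2)[C@H]13 | intermediate
22 | 8α,9α-epoxy-6β-(TBS-oxy)-17-(TBDPS-oxy)labd-13-ene-19,20:15,16-diolide | CC(C)(C)[Si](C)(C)O[C@@H]1C[C@@]2(CO[Si](c3ccccc3)(c3ccccc3)C(C)(C)C)O[C@@]2(CCC2=CC(=O)OC2)[C@]23CCC[C@](C)(C(=O)OC2)[C@H]13 | intermediate
23 | 8α,9α-epoxy-17-hydroxy-6β-(TBS-oxy)labd-13-ene-19,20:15,16-diolide | CC(C)(C)[Si](C)(C)O[C@@H]1C[C@@]2(CO)O[C@@]2(CCC2=CC(=O)OC2)[C@]23CCC[C@](C)(C(=O)OC2)[C@H]13 | intermediate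
24 | 8β,17-epoxy-9α-hydroxy-6β-(TBS-oxy)labd-13-ene-19,20:15,16-diolide | CC(C)(C)[Si](C)(C)O[C@@H]1C[C@@]2(CO2)[C@](O)(CCC2=CC(=O)OC2)[C@]23CCC[C@](C)(C(=O)OC2)[C@H]13 | intermediate
25 | (13R)-8β,17:9α,13-diepoxy-6β-(TBS-oxy)labdane-19,20:15,16-diolide | CC(C)(C)[Si](C)(C)O[C@@H]1C[C@@]2(CO2)[C@]2(CC[C@]3(CC(=O)OC3)O2)[C@]23CCC[C@](C)(C(=O)OC2)[C@H]13 | intermediate
26 | (13R)-8β,17:9α,13:15,16-triepoxy-15-hydroxy-6β-(TBS-oxy)labdan-19,20-olide | CC(C)(C)[Si](C)(C)O[C@@H]1C[C@@]2(CO2)[C@]2(CC[C@]3(CC(O)OC3)O2)[C@]23CCC[C@](C)(C(=O)OC2)[C@H]13 | intermediate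
27 | (13R)-8β,17:9α,13:15,16-triepoxy-6β-(TBS-oxy)labd-14-en-19,20-olide | CC(C)(C)[Si](C)(C)O[C@@H]1C[C@@]2(CO2)[C@]2(CC[C@]3(C=COC3)O2)[C@]23CCC[C@](C)(C(=O)OC2)[C@H]13 | intermediate
28 | (13R)-8β,17:9α,13:15,16-triepoxy-6β-hydroxylabd-14-en-19,20-olide | O[C@@H]1C[C@@]2(CO2)[C@]2(CC[C@]3(C=COC3)O2)[C@]23CCC[C@](C)(C(=O)OC2)[C@H]13 | intermediate
29 | (4S,5R,6R,8R,9S,10S,13R)-6β-acetoxy-8β,17:9α,13:15,16-triepoxylabd-14-en-19,20-olide | CC(=O)O[C@@H]1C[C@@]2(CO2)[C@]2(CC[C@]3(C=COC3)O2)[C@]23CCC[C@](C)(C(=O)OC2)[C@H]13 | target

## Step count and least certain steps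

Total step count: 18. Longest linear sequence: 17 steps (steps 1–6 and 8–18, from 1 and 2 to 29); step 7 is a one-step branch.

Step 15 (key step). Three things can go wrong. First, the facial selection at C13 in the oxa-Michael closure has little steric bias, so both spiro epimers may form. Second, the 6β-silyl group may migrate to the C17 alkoxide before the Payne step, because the two oxygens are syn on ring B. Third, the Payne equilibrium may not be drained if the conjugate addition is slow. The fallback separates the events and makes the oxirane by a different bond construction. It sets out from 22, which is desilylated with acetic acid-buffered Bu4NF to the epoxy alcohol 23, isolated in this variant. An Appel reaction (I2, PPh3, imidazole) gives the 17-iodo-8α,9α-epoxide F1. Zinc dust in ethanol opens it reductively to the 9α-hydroxy-8(17)-ene F2. Catalytic DBU closes the oxolane to the spiro lactone with an exocyclic alkene F3; the oxa-Michael is then run alone and under equilibrium. Ozonolysis with Me2S work-up gives the C8 ketone F4. Dimethylsulfonium methylide (Me3SI, KN(SiMe3)2) attacks the ketone from the open α face and places the oxygen on the β face (Corey–Chaykovsky epoxidation). The fallback comes back to the route at 25.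

Step 8. The tetrasubstituted diene is congested in its s-cis form, so the cycloaddition may be slow and a [1,5]-hydrogen shift from C20 to C7 may compete. The facial control by the C4 amide is argued from allylic strain, not from precedent on this diene. The fallback uses a doubly activated, symmetrical dienophile and corrects the oxidation levels afterwards. It sets out from 10, which is heated with dimethyl but-2-ynedioate; a catalytic amount of DBU then closes the C20 hydroxyl onto the C11 ester to give the lactone ester F5. Reduction with i-Bu2AlH at −78 °C gives the lactol alcohol F6. Selective silylation of the primary allylic hydroxyl with TBDPSCl and imidazole comes back to the route at 14.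

Step 9. The hindered tertiary amide may resist the acyl transfer under acid that the primary silyl ether and the enal still tolerate. The fallback removes the auxiliary by reduction. It sets out from 14, whose amide is reduced with Cp2Zr(H)Cl to the C19 aldehyde F7. Aqueous oxalic acid hydrolyses the enol ether and lets C20–OH close onto the C19 aldehyde, giving the 19,20-lactol F8. Oxidation of the lactol with Ag2CO3 on Celite comes back to the route at 15.

Step 13. Protodeboronation or opening of the base-sensitive bromobutenolide under the aqueous basic coupling conditions may lower the conversion. The fallback uses a base-free organozinc coupling. It sets out from 18: hydroboration with 9-BBN and oxidation with NaBO3·4H2O give the primary alcohol F9. I2, PPh3 and imidazole give the iodide F10. Zinc insertion (Zn, LiCl, THF) and Negishi coupling with 19 under Pd(PPh3)4 come back to the route at 21.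

Step 16. Over-reduction of the lactol, or attack of the hydride on the δ-lactone, may occur if the two lactones differ less in rate than expected. The fallback avoids hydride and the lactol altogether. It sets out from 25: only the γ-lactone has α-hydrogens, so KN(SiMe3)2 with (PhO)2P(O)Cl at −78 °C (electrophile present during deprotonation, to outrun β-elimination of the C9 oxygen) gives the ketene acetal phosphate F11. Reduction with Bu3SnH under Pd(PPh3)4 gives the enol ether and comes back to the route at 27.

## Further compounds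

F1 | step 15 | 8α,9α-epoxy-17-iodo-6β-(TBS-oxy)labd-13-ene-19,20:15,16-diolide | CC(C)(C)[Si](C)(C)O[C@@H]1C[C@@]2(CI)O[C@@]2(CCC2=CC(=O)OC2)[C@]23CCC[C@](C)(C(=O)OC2)[C@H]13
F2 | step 15 | 9α-hydroxy-6β-(TBS-oxy)labda-8(17),13-diene-19,20:15,16-diolide | CC(C)(C)[Si](C)(C)O[C@@H]1CC(=C)[C@](O)(CCC2=CC(=O)OC2)[C@]23CCC[C@](C)(C(=O)OC2)[C@H]13
F3 | step 15 | (13R)-9α,13-epoxy-6β-(TBS-oxy)labd-8(17)-ene-19,20:15,16-diolide | CC(C)(C)[Si](C)(C)O[C@@H]1CC(=C)[C@]2(CC[C@]3(CC(=O)OC3)O2)[C@]23CCC[C@](C)(C(=O)OC2)[C@H]13
F4 | step 15 | (13R)-9α,13-epoxy-8-oxo-6β-(TBS-oxy)-17-norlabdane-19,20:15,16-diolide | CC(C)(C)[Si](C)(C)O[C@@H]1CC(=O)[C@]2(CC[C@]3(CC(=O)OC3)O2)[C@]23CCC[C@](C)(C(=O)OC2)[C@H]13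
F5 | step 8 | methyl 6-ethoxy-11-oxo-11,20-epoxy-12,13,14,15,16-pentanorlabda-5,8-dien-17-oate 19-[(2R)-2-(methoxymethyl)pyrrolidide] | CCOC1=C2[C@@](C)(C(=O)N3CCC[C@@H]3COC)CCC[C@@]23COC(=O)C3=C(C(=O)OC)C1
F6 | step 8 | 6-ethoxy-11,20-epoxy-11,17-dihydroxy-12,13,14,15,16-pentanorlabda-5,8-dien-19-oic acid (2R)-2-(methoxymethyl)pyrrolidide | CCOC1=C2[C@@](C)(C(=O)N3CCC[C@@H]3COC)CCC[C@@]23COC(O)C3=C(CO)C1
F7 | step 9 | 6-ethoxy-11,20-epoxy-11-hydroxy-17-(TBDPS-oxy)-12,13,14,15,16-pentanorlabda-5,8-dien-19-al | CCOC1=C2[C@@](C)(C=O)CCC[C@@]23COC(O)C3=C(CO[Si](c2ccccc2)(c2ccccc2)C(C)(C)C)C1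
F8 | step 9 | 19,20-epoxy-19-hydroxy-6,11-dioxo-17-(TBDPS-oxy)-12,13,14,15,16-pentanorlabd-8-ene (19,20-lactol) | O=C1CC(CO[Si](c2ccccc2)(c2ccccc2)C(C)(C)C)=C(C=O)[C@]23CCC[C@](C)(C(O)OC2)[C@H]13
F9 | step 13 | 12-hydroxy-6β-(TBS-oxy)-17-(TBDPS-oxy)-13,14,15,16-tetranorlabd-8-en-19,20-olide | CC(C)(C)[Si](C)(C)O[C@@H]1CC(CO[Si](c2ccccc2)(c2ccccc2)C(C)(C)C)=C(CCO)[C@]23CCC[C@](C)(C(=O)OC2)[C@H]13
F10 | step 13 | 12-iodo-6β-(TBS-oxy)-17-(TBDPS-oxy)-13,14,15,16-tetranorlabd-8-en-19,20-olide | CC(C)(C)[Si](C)(C)O[C@@H]1CC(CO[Si](c2ccccc2)(c2ccccc2)C(C)(C)C)=C(CCI)[C@]23CCC[C@](C)(C(=O)OC2)[C@H]13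
F11 | step 16 | (13R)-15-(diphenoxyphosphoryloxy)-8β,17:9α,13:15,16-triepoxy-6β-(TBS-oxy)labd-14-en-19,20-olide | CC(C)(C)[Si](C)(C)O[C@@H]1C[C@@]2(CO2)[C@]2(CC[C@]3(C=C(OP(=O)(Oc4ccccc4)Oc4ccccc4)OC3)O2)[C@]23CCC[C@](C)(C(=O)OC2)[C@H]13
A1 | alternative 1 | (8aS)-8a-[(benzyloxy)methyl]-3,4,8,8a-tetrahydronaphthalene-1,6(2H,7H)-dione | O=C1C=C2CCCC(=O)[C@@]2(COCc2ccccc2)CC1
A2 | alternative 2 | ethyl 20-(benzyloxy)-15,16-epoxy-3-oxolabda-8(17),13(16),14-trien-19-oate (4α-methyl, 5α-H, 9α-H) | CCOC(=O)[C@@]1(C)C(=O)CC[C@]2(COCc3ccccc3)[C@@H](CCc3ccoc3)C(=C)CC[C@@H]12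
A3 | alternative 3 | 6β-acetoxy-8β,17:15,16-diepoxy-9α-hydroxylabda-13(16),14-dien-19,20-olide | CC(=O)O[C@@H]1C[C@@]2(CO2)[C@](O)(CCc2ccoc2)[C@]23CCC[C@](C)(C(=O)OC2)[C@H]13
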